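At early times the noon run's first reading gives a rate of 0.0128 M h⁻¹, which you take as the catalyst path, and from here on you freeze that path's rate per unit of [substrate] at its first value.

| setting | noon | dawn | spring | dusk |
|---|---|---|---|---|
| substrate | 0.500 M | 0.200 M | 1.00 M | 0.500 M |
| free catalyst | 0.0150 M | 0.0150 M | 0.0150 M | 0.00370 M |
| time |  |  |  | 35 h |

- noon run (time / h: [target] / M): 1.6: 0.0205; 4.7: 0.0673; 9.0: 0.1337; 14: 0.2115; 20: 0.2978; 27: 0.3674; 35: 0.4150
- dawn run (time / h: [target] / M): 1.6: 0.0129; 4.7: 0.0318; 9.0: 0.0638; 14: 0.0932; 20: 0.1143; 27: 0.1432; 35: 0.1595
- spring run (time / h: [target] / M): 1.6: 0.0289; 4.7: 0.1061; 9.0: 0.2404; 14: 0.4305; 20: 0.6502; 27: 0.8248; 35: 0.9243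

(each reading ± 0.002 M)

- Overall: substrate -> target, with free catalyst as catalyst.
- Constant volume, constant temperature.
- The analysis sees a species whether free or bound.
- An order is taken over about fifteen percent of the charge, up and down.

* the power of [substrate] that the first rate follows, about the charge of the noon run; measure it at two percent of substrate made into target (one fixed amount of target, the same in the runs compared)
* the dawn run starts with 0.300 M less of substrate than the noon run, and with no target. Compared where both hold the same amount of substrate, once fifteen percent of what the dawn run was charged with has turned into target, is the dawn run faster, slower or alike (within a tenth)?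
* target in the dusk run at 35 h, as a share of the substrate charged

1. Midway through the spring run, between 14 h and 20 h, the substrate is about 0.460 M, close to the noon charge, yet the rate is 0.0366 M h⁻¹, faster than that first rate. Charge the excess to target times substrate (autocatalysis), and you read k = 0.0958 M⁻¹ h⁻¹.

2. Fold this into N, k times the substrate charge times the time, the number of e-foldings open to target feeding on itself; for the dusk run 1.68. N holds no catalyst, so the noon run at 35 h has the same N.

3. One number is not enough, since you still need the seed σ, the first rate over k times the charge squared. Assuming first order in catalyst, which these runs leave untested, σ is 0.132 for the dusk run and 0.535 for the noon run. The share x then obeys (x+σ)/(1−x) = σ·exp(N(1+σ)).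

4. For the noon run this gives 80.9% against a reading of 83.0%, so you commit to 39.8% for the dusk run.

5. The first readings of the dawn and spring runs, taken at one time and across their two charges, give an order near 0.501, which you carry over as your estimate about the noon charge. At equal substrate the dawn run holds 0.0300 M of target, less than the noon run's 0.330 M, so you expect it slower.

6. The forecast says 0.5, slower and 26%, adding “A lower order would give more, so the range is skewed high.” Its dusk value is the noon run with its clock scaled as if first order in everything but substrate, and it lies below yours.

7. The flask gives 0.55, slower (rate ratio 0.69) and 45.7%.

    free catalyst + substrate ⇌ catalyst-substrate complex, settled at all times (1.970 M⁻¹)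
    catalyst-substrate complex → target + free catalyst (1.760 h⁻¹)
    substrate + target → 2 target (0.1148 M⁻¹ h⁻¹)
    free catalyst + target → spent catalyst + target (0.1984 M⁻¹ h⁻¹)

Take the step by which substrate and target make more target out of the dusk run, and the share falls from 45.7% to 20.0%. That is close to 19.9%, which is 1 − exp(−σN), your frozen catalyst path with the growth in target removed. In your reckoning, cutting the catalyst shrinks σ and leaves N as it was. In the dawn run, whose first reading gives σ = 2.10, the formula puts target at a quarter of the charge at 6.72 h, and the flask reaches it at 7.08 h.

(The earlier runs and the new flask were generated by integration from invented constants.)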